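## Structural features

The target is a trans-2,3-disubstituted 2,3-dihydrobenzofuran. C2 carries a 3,4-dihydroxyphenyl group (ring B), C3 a methyl ester, and the fused benzene ring (ring A) has four contiguous substituents: C3a (bonded to C3), C4 (an (E)-propenoate), C7a (bonded to O1) and C7 (a free hydroxyl). The propenoate is esterified with the secondary hydroxyl of (R)-3-(3,4-dihydroxyphenyl)lactic acid (ring C), whose carboxyl group is free, so a methyl ester, an enoate ester and a free acid must be told apart. C2 (S) and C3 (S) are adjacent and trans; the third stereocentre (R) sits in the lactate unit, remote from the core and best taken from the chiral pool. Several sites are fragile: C3–H is benzylic, α to the ester and β to O1, so base epimerises C3 and opens the ring by E1cB; C2–O1 is a para-oxygenated benzylic ether and is acid-sensitive; the catechols oxidise easily; and the enoate rules out hydrogenolysis once it is in place. The real difficulty is ring A, with two adjacent oxygens next to two adjacent carbon substituents, together with the trans stereodiad and a global deprotection that the core survives. The key step exploits exactly this ring A pattern: a furan tethered through its C2 to an ethynyl ether delivers O1 on C7a beside a hydroxyl on C7, with furan C2–C5 becoming C3a–C6, the alkyne carbons becoming C7a and C7, and the furan oxygen becoming the C7 hydroxyl.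

## Logic of the disconnections

35 is traced back to 34 by re-forming six O–benzyl bonds (five phenolic ethers and the ester of the lactate carboxyl). The cut is made there because one Lewis-acid operation can then uncover every acidic group at the end without hydrogen (which the enoate would not survive) and without base (which C3–H would not survive). The gain is that all earlier intermediates carry only groups stable to alkoxide, organolithium, hydride and oxidants. The demand is chemoselectivity: the methyl ester, the enoate and the C2–O1 bond must outlast the debenzylation.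

34 is cut at the C=C bond of the C4 propenoate into 29 and 33. The two halves, each with its own stereochemistry, then meet late, and the (E)-geometry is made together with the bond. The gain is a dihydrobenzofuran aldehyde and a lactate-derived phosphonate of similar size. The demand is an olefination base too weak to remove C3–H. 33 is opened at its acyl C–O bond to 31 and 32, and 31 at three O–benzyl bonds to 30; this only requires that the secondary hydroxyl of 30 stays free during benzylation.

Between 29 and 23 no skeletal bond is cut; the chain 29, 28, 27, 25, 24, 23 changes only oxidation levels and protecting groups. The C4 formyl group goes back to a cyclic acetal, the C3 methyl ester goes back through the acid to a silyl-protected hydroxymethyl group, and the C7 benzyl ether goes back to the phenol. The reason is that an ester at C3 must not exist while the ynol ether is made, and the phenol from the key step must be masked before any oxidation. The gain is that 23 bears only groups compatible with the chemistry before it. The demand is an oxidation at C3 that passes through an epimerisable, elimination-prone aldehyde and must therefore be neutral and fast.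

In 23 the bonds C3a–C7a and C6–C7 are cut and the C7 oxygen is returned to bridge C3a and C6 as a furan oxygen, which gives 20. This removes ring A and the dihydrofuran ring at once and replaces a benzene with four contiguous positions by a 2,3-disubstituted furan and a two-carbon ether. The gain is an open-chain compound whose two stereocentres are those of an aldol and whose two adjacent ring oxygens need no separate oxidation. The demand is that furan C2 attacks the oxygen-bearing alkyne carbon, that the arene oxide opens towards the C7 hydroxyl, and that the cascade outruns ionisation of the benzylic C–O bond.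

20 is cut at the O–C(sp) bond to 16 and 17, the latter supplying C7a and C7. Addition of an alkoxide to a chloroalkyne followed by elimination is the general route to ethynyl ethers of secondary alcohols. The gain is a secondary benzylic alcohol and a commodity chemical. The demand is compatibility with a potassium alkoxide and n-BuLi: 16 may hold no carbonyl group and no acidic C–H next to the carbinol, which fixes the future ester carbon as a protected primary alcohol.

16 is traced through its Si–O bond to 15 and through the reductively cleaved N–acyl bond to 14. 14 is cut at the bond between the furyl-bearing carbon and the carbinol carbon (the future C3–C2 bond) into 11 and 12. An auxiliary-controlled syn-aldol forms this bond and both stereocentres in one step, and the syn arrangement is the one that closes to the trans ring. The gain is two fragments of similar size, one of them purchasable. The demand is a (Z)-enolate, facial control by the auxiliary, and a Lewis acid that spares the acetal.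

11 is cut at the N–acyl bond to 8 and 9. 8 is related by oxidation level to 6, which is cut at the furan C2–CH2 bond to 3 and 4. 3 is opened at its acetal C–O bonds to 1 and 2. These cuts end in purchasable compounds. The demands are regioselective metalation at furan C2, between the ring oxygen and the acetal, and an oxidation gentle enough for the furan.

## Other disconnections considered

Alternative 1: The cut runs through C3–C3a and O1–C2 and divides the core into two C6–C3 units, the caffeate A1 and the rosmarinate A2.
- **Forward step:** Ag2O oxidises both phenols. The ester-bearing alkene carbon of the A1 radical bonds to the ring carbon of A2 that lies between its free hydroxyl and its side chain, and the phenol oxygen adds to the resulting para-quinone methide to give A3.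
- **In its favour:** ring A, the complete side chain and every carbon of the target are in place before the key step. No auxiliary or precious metal is needed, and the trans arrangement is the thermodynamic result of the quinone methide closure. On step economy and convergence it is clearly better than the chosen plan.
- **Against it here:** two different phenols are oxidised together, so homo-coupling and other carbon–carbon and carbon–oxygen coupling modes compete with the wanted cross-coupling. The two new stereocentres form under no control beyond a remote lactate centre, so both trans diastereomers are to be expected in similar amounts.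
- **Comparison:** both plans close the dihydrofuran ring in the key step and both should give the trans relationship (equal). The chosen plan uses a tether that allows one regiochemistry and brings in auxiliary-set stereocentres, where the alternative relies on statistical radical pairing. The alternative wins on length; the chosen plan wins on regio- and absolute stereocontrol.

Alternative 2: The cut is the C3–C3a bond, read as the result of a 1,2-shift. The retron is the flavanone A4, in which that ring A carbon is still bonded to the ketone carbon.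
- **Forward step:** in HC(OMe)3 with H2SO4 the ketone is ketalised and enolised, PhI(OAc)2 attacks C3, and loss of iodobenzene is assisted by migration of the ring A carbon from the ketal carbon to C3. The pyranone contracts to the dihydrofuran and the former ketone carbon emerges as the methyl ester of A5.
- **In its favour:** C2 is untouched, so its configuration is carried over from A4. The ester arrives at its final oxidation level, which the chosen plan reaches only by a later oxidation (better). The bromine at C4 would let the propenoate be attached in one Heck step, so the sequence after the key step is shorter (better). The reaction type is established for flavanones (at least equal on precedent).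
- **Against it here:** A4 needs a 2-hydroxyacetophenone already flanked by bromine and benzyloxy, so the four contiguous substituents of ring A are paid for in a lengthy arene synthesis. An enantioenriched flavanone can racemise by reversible ring opening in acid. Migration of the electron-rich ring B and dehydrogenation to the flavone are plausible side paths, and concentrated acid meets three benzyl ethers.
- **Comparison:** structurally the alternative rearranges a preformed arene, while the chosen plan builds the arene. Both are cationic rearrangements that leave C2 alone and let C3 settle trans (equal). Overall length is probably equal or somewhat shorter for the alternative. The chosen plan is more secure on enantiopurity, because an auxiliary aldol sets both centres and nothing afterwards can racemise them.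

Alternative 3: The cut runs through C5–C6 and C7–C7a; ring A is again made de novo, but by cycloaddition.
- **Forward step:** the vinylketene acetal A6 acts as a Diels–Alder diene towards but-3-yn-2-one A7. Its terminal CH2 bonds to the unsubstituted alkyne carbon (C5–C6) and its ketene acetal carbon to the acetyl-bearing carbon (C7–C7a). Loss of t-BuMe2SiOH aromatises the adduct to A8.
- **In its favour:** like the chosen plan it needs no pre-built tetrasubstituted arene (equal). The regiochemistry follows from the polarisation of both partners. The C3 ester and the C4 acetal are already at their final oxidation levels (better than the chosen plan).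
- **Against it here:** C7 arrives as an acetyl group and needs a Baeyer–Villiger oxidation and acetate cleavage to become the hydroxyl, next to an electron-rich ring. A6 must be made by enolising a lactone that also carries the acidic C3–H of the ester, so enolisation at the wrong site and β-elimination of the lactone oxygen threaten. The diene is hydrolytically labile and the cycloaddition is intermolecular.
- **Comparison:** both plans build ring A last. The chosen cascade closes two rings in one operation and delivers the C7 hydroxyl directly under the regiocontrol of a tether, where the alternative closes one ring under electronic control and adds redox steps. Step count is likely equal or in favour of the chosen plan; the oxidation level at C3 favours the alternative.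

Key step: step 9

Remarks on the chemistry (one line each):
- Ring atoms are numbered as in the benzofuran product throughout.
- The precursor of the key step carries the future C3 ester carbon as a TBDPS-protected hydroxymethyl group: an ester or acid there would put an acidic hydrogen β to the ynol ether oxygen (retro-aldol and E1cB under the potassium alkoxide and n-BuLi), and a free acid adds to an ynol ether. The bonds formed, the rings closed and the skeletons of 20 and 23 are unchanged.
- The future C4 formyl carbon is carried as a 5,5-dimethyl-1,3-dioxane acetal, which directs the furan metalation, survives all basic steps and is removed independently of the silyl ether.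
- Configuration check: an ester analogue of 20 would be (2R,3S) and is the syn-aldol isomer; it maps without change of geometry onto the (2S,3S) trans ester. For the hydroxymethyl-derived compounds the same geometry reads (2R,3S) for 20 and (2S,3R) for 23, because CIP priorities at C3 change. No configuration needs correcting, and C3 needs no epimerisation.
- Diazomethane is avoided (iodomethane/KHCO3), and dichloroacetylene is only formed and consumed in solution.
- Assumption: sodium (R)-danshensu 30 is purchased.

## Route

Step 1
Reactants: 1 furan-3-carbaldehyde; 2 2,2-dimethylpropane-1,3-diol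
Product: 3 2-(furan-3-yl)-5,5-dimethyl-1,3-dioxane
Conditions: PPTS (cat.), toluene, reflux, Dean–Stark
Reagents that add atoms: none
Why: Acid-catalysed acetalisation with azeotropic removal of water; the six-membered acetal is robust towards organolithiums, KH and hydride and later directs metalation.

Step 2
Reactants: 3 2-(furan-3-yl)-5,5-dimethyl-1,3-dioxane; 4 oxirane
Product: 6 2-[3-(5,5-dimethyl-1,3-dioxan-2-yl)furan-2-yl]ethan-1-ol, via 2-lithiofuran 5 (not isolated)
Conditions: n-BuLi, THF, −78 → 0 °C; 4, 0 °C → rt; H2O
Reagents that add atoms: none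
Why: Directed ortho-metalation: furan C2 is the most acidic position and lithium is held by the acetal oxygens, so deprotonation should occur between the ring oxygen and the acetal. 2-Furyllithiums open oxirane by SN2 to give 2-(2-hydroxyethyl)furans.

Step 3
Reactants: 6 2-[3-(5,5-dimethyl-1,3-dioxan-2-yl)furan-2-yl]ethan-1-ol
Product: 8 2-[3-(5,5-dimethyl-1,3-dioxan-2-yl)furan-2-yl]acetic acid, via aldehyde 7 (not isolated)
Conditions: TEMPO (cat.), PhI(OAc)2, NaHCO3, MeCN/H2O, 0 °C → rt
Reagents that add atoms: water, O
Why: Oxoammonium (TEMPO) oxidation with PhI(OAc)2 as terminal oxidant takes the primary alcohol through the aldehyde hydrate to the acid under buffered, near-neutral conditions that should spare the furan and the acetal.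

Step 4
Reactants: 8 2-[3-(5,5-dimethyl-1,3-dioxan-2-yl)furan-2-yl]acetic acid; 9 (4S)-4-benzyl-1,3-oxazolidin-2-one
Product: 11 (4S)-4-benzyl-3-{2-[3-(5,5-dimethyl-1,3-dioxan-2-yl)furan-2-yl]acetyl}-1,3-oxazolidin-2-one, via mixed pivalic anhydride 10 (not isolated)
Conditions: PivCl, Et3N, THF, −20 °C; then 9, LiCl, −20 °C → rt
Reagents that add atoms: none
Why: Mixed-anhydride N-acylation of the oxazolidinone with LiCl/Et3N activation; it avoids an acid chloride of an acid-sensitive furan and needs no strong base.

Step 5
Reactants: 11 (4S)-4-benzyl-3-{2-[3-(5,5-dimethyl-1,3-dioxan-2-yl)furan-2-yl]acetyl}-1,3-oxazolidin-2-one; 12 3,4-bis(benzyloxy)benzaldehyde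
Product: 14 (4S)-4-benzyl-3-{(2R,3S)-3-[3,4-bis(benzyloxy)phenyl]-2-[3-(5,5-dimethyl-1,3-dioxan-2-yl)furan-2-yl]-3-hydroxypropanoyl}-1,3-oxazolidin-2-one, via (Z)-boron enolate 13 (not isolated)
Conditions: Bu2BOTf, i-Pr2NEt, CH2Cl2, −78 → 0 °C; 12, −78 → 0 °C; pH 7 buffer, MeOH, H2O2, 0 °C
Reagents that add atoms: none
Why: Evans syn-aldol: soft enolisation gives the (Z)-boron enolate, which adds through a Zimmerman–Traxler chair with the imide dipoles opposed, on the face away from the benzyl group of the auxiliary. This sets (2R) and (3S) of the propanoyl chain, the syn pair that corresponds to the trans ring.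

Step 6
Reactants: 14 the syn-aldol imide
Product: 15 (1S,2R)-1-[3,4-bis(benzyloxy)phenyl]-2-[3-(5,5-dimethyl-1,3-dioxan-2-yl)furan-2-yl]propane-1,3-diol
Conditions: LiBH4, MeOH (1 equiv), THF, 0 °C
Reagents that add atoms: none
Why: LiBH4 reduces the exocyclic imide carbonyl chemoselectively and releases the auxiliary without touching either stereocentre. Removing the carbonyl also removes the acidic α-hydrogen and the retro-aldol path before any strong base is used.

Step 7
Reactants: 15 the 1,3-diol
Product: 16 (1S,2R)-1-[3,4-bis(benzyloxy)phenyl]-3-[(tert-butyldiphenylsilyl)oxy]-2-[3-(5,5-dimethyl-1,3-dioxan-2-yl)furan-2-yl]propan-1-ol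
Conditions: TBDPSCl, imidazole, CH2Cl2, 0 °C → rt
Reagents that add atoms: tert-butyl(chloro)diphenylsilane, CC(C)(C)[Si](Cl)(c1ccccc1)c1ccccc1
Why: The bulky silyl chloride discriminates the primary from the hindered secondary benzylic hydroxyl; TBDPS is chosen for its low tendency to migrate to a neighbouring alkoxide.

Step 8
Reactants: 16 the mono-silylated diol; 17 trichloroethylene
Product: 20 tert-butyl{[(2R,3S)-3-[3,4-bis(benzyloxy)phenyl]-2-[3-(5,5-dimethyl-1,3-dioxan-2-yl)furan-2-yl]-3-(ethynyloxy)propyl]oxy}diphenylsilane, via dichlorovinyl ether 18 (not isolated), via lithium alkynyl ether 19 (not isolated)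
Conditions: KH, THF, 0 °C; 17, −50 °C → rt; n-BuLi (2.4 equiv), −78 °C; MeOH, −78 °C
Reagents that add atoms: none
Why: Alkynyl ether synthesis by addition–elimination: the potassium alkoxide adds anti to dichloroacetylene formed in situ from 17 to give the (E)-1,2-dichlorovinyl ether; n-BuLi then dehydrochlorinates it and exchanges chlorine for lithium, and methanol protonates the lithium alkynyl ether. Because 16 has no carbonyl group and no acidic C–H, neither retro-aldol cleavage nor β-elimination can compete. The product is kept cold and used at once, since benzylic ynol ethers rearrange on heating.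

Step 9
Reactants: 20 the ethynyl ether
Product: 23 (2S,3R)-2-[3,4-bis(benzyloxy)phenyl]-3-{[(tert-butyldiphenylsilyl)oxy]methyl}-4-(5,5-dimethyl-1,3-dioxan-2-yl)-2,3-dihydro-1-benzofuran-7-ol, via oxepine 21 (not isolated), via arene oxide 22 (not isolated)
Conditions: Ph3PAuNTf2 (5 mol%), CH2Cl2 (0.02 M), 4 Å molecular sieves, −20 °C → rt
Reagents that add atoms: none
Why: Cationic monovalent gold binds the ynol ether, which is polarised like a ketene oxonium ion so that the oxygen-bearing carbon is the electrophile; furan C2, the position carrying the tether, attacks it in a 5-exo-dig closure that forms C3a–C7a and the dihydrofuran ring. The resulting cyclopropyl gold carbene opens the furan to a dienal gold carbene, whose carbonyl oxygen adds to the carbene carbon to give oxepine 21; 6π electrocyclisation to arene oxide 22 forms C6–C7 and closes the six-membered ring. The epoxide opens at C6 because the cation formed there is conjugated with the lone pair of O1 on C7a, and a 1,2-hydride shift with tautomerisation leaves the former furan oxygen on C7 as the phenol. The closest known reaction type is the gold-catalysed furan–yne phenol synthesis with ethynyl ether tethers, which converts 2-(furan-2-yl)ethyl ethynyl ethers into 7-hydroxy-2,3-dihydrobenzofurans. No stereocentre is created: C2 and C3 come unchanged from the aldol, and C3, now without an acidic hydrogen, cannot epimerise. The step needs attack on the oxygen-bearing alkyne carbon (secured by the polarisation and by the three-atom tether, which allows only the 5-exo mode), regioselective arene oxide opening (secured by O1), and chemoselectivity over ionisation or sigmatropic loss of the electron-rich benzylic ynol ether (addressed by low temperature, dilution and the speed of the intramolecular attack).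

Step 10
Reactants: 23 the C7 phenol
Product: 24 {[(2S,3R)-7-(benzyloxy)-2-[3,4-bis(benzyloxy)phenyl]-4-(5,5-dimethyl-1,3-dioxan-2-yl)-2,3-dihydro-1-benzofuran-3-yl]methoxy}(tert-butyl)diphenylsilane
Conditions: BnBr, K2CO3, DMF, rt
Reagents that add atoms: benzyl bromide, BrCc1ccccc1
Why: Williamson etherification of the phenol; benzyl matches the other phenol protecting groups and shields the electron-rich ring from the oxidant of step 12.

Step 11
Reactants: 24 the silyl ether
Product: 25 [(2S,3R)-7-(benzyloxy)-2-[3,4-bis(benzyloxy)phenyl]-4-(5,5-dimethyl-1,3-dioxan-2-yl)-2,3-dihydro-1-benzofuran-3-yl]methanol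
Conditions: Bu4NF, THF, 0 °C → rt
Reagents that add atoms: none
Why: Fluoride-mediated desilylation; the molecule holds no ester or other base-sensitive group at this stage, so the basicity of the fluoride is harmless.

Step 12
Reactants: 25 the primary alcohol
Product: 27 (2S,3S)-7-(benzyloxy)-2-[3,4-bis(benzyloxy)phenyl]-4-(5,5-dimethyl-1,3-dioxan-2-yl)-2,3-dihydro-1-benzofuran-3-carboxylic acid, via aldehyde 26 (not isolated)
Conditions: TEMPO (cat.), PhI(OAc)2, NaHCO3, MeCN/H2O, 0 °C → rt
Reagents that add atoms: water, O
Why: TEMPO/PhI(OAc)2 oxidation through the aldehyde hydrate to the acid; the buffered, non-basic medium should keep the C3 aldehyde from ring opening and the acetal from hydrolysis. Any epimerisation at C3 would favour the trans isomer that is wanted.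

Step 13
Reactants: 27 the C3 acid
Product: 28 methyl (2S,3S)-7-(benzyloxy)-2-[3,4-bis(benzyloxy)phenyl]-4-(5,5-dimethyl-1,3-dioxan-2-yl)-2,3-dihydro-1-benzofuran-3-carboxylate
Conditions: MeI, KHCO3, DMF, rt
Reagents that add atoms: iodomethane, CI
Why: O-alkylation of the carboxylate; hydrogencarbonate is too weak a base to deprotonate C3.

Step 14
Reactants: 28 the acetal ester
Product: 29 methyl (2S,3S)-7-(benzyloxy)-2-[3,4-bis(benzyloxy)phenyl]-4-formyl-2,3-dihydro-1-benzofuran-3-carboxylate
Conditions: 1 M HCl, THF, rt
Reagents that add atoms: water, O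
Why: Acid-catalysed acetal hydrolysis releases the aryl aldehyde under conditions that leave the methyl ester and the benzyl ethers alone.

Step 15
Reactants: 30 sodium (2R)-3-(3,4-dihydroxyphenyl)-2-hydroxypropanoate
Product: 31 benzyl (2R)-3-[3,4-bis(benzyloxy)phenyl]-2-hydroxypropanoate
Conditions: BnBr, K2CO3, DMF, rt
Reagents that add atoms: benzyl bromide, BrCc1ccccc1
Why: Chemoselective O-alkylation: carbonate ionises the carboxylate and the two phenols but not the secondary alcohol, so one step gives the benzyl ester bis(benzyl ether) with the hydroxyl free and the stereocentre untouched.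

Step 16
Reactants: 31 the protected lactate; 32 2-(diethoxyphosphoryl)acetic acid
Product: 33 benzyl (2R)-3-[3,4-bis(benzyloxy)phenyl]-2-{[2-(diethoxyphosphoryl)acetyl]oxy}propanoate
Conditions: EDC·HCl, DMAP (cat.), CH2Cl2, 0 °C → rt
Reagents that add atoms: none
Why: Steglich-type carbodiimide esterification of the secondary alcohol; the neutral conditions should not racemise the α-acyloxy ester.

Step 17
Reactants: 29 the C4 aldehyde; 33 the phosphonate
Product: 34 methyl (2S,3S)-7-(benzyloxy)-4-[(E)-3-{[(2R)-1-(benzyloxy)-3-[3,4-bis(benzyloxy)phenyl]-1-oxopropan-2-yl]oxy}-3-oxoprop-1-en-1-yl]-2-[3,4-bis(benzyloxy)phenyl]-2,3-dihydro-1-benzofuran-3-carboxylate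
Conditions: LiCl, i-Pr2NEt, MeCN, rt
Reagents that add atoms: none
Why: Horner–Wadsworth–Emmons olefination under Masamune–Roush conditions: the lithium-chelated phosphonate is acidic enough for a tertiary amine, which cannot deprotonate C3–H. The (E)-enoate should therefore form without epimerisation or ring opening.

Step 18
Reactants: 34 the hexabenzyl compound
Product: 35 monomethyl lithospermate
Conditions: BCl3, C6HMe5, CH2Cl2, −78 → −20 °C; MeOH
Reagents that add atoms: none
Why: Lewis-acid debenzylation with a non-basic cation scavenger: BCl3 activates the benzyl ethers and the benzyl ester, and pentamethylbenzene traps the benzyl cations by Friedel–Crafts alkylation. At low temperature the methyl ester, the enoate and its double bond should be left intact.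

## Compound list

1 | furan-3-carbaldehyde | O=Cc1ccoc1 | starting material
2 | 2,2-dimethylpropane-1,3-diol | CC(C)(CO)CO | starting material
3 | 2-(furan-3-yl)-5,5-dimethyl-1,3-dioxane | CC1(C)COC(c2ccoc2)OC1 | intermediate
4 | oxirane | C1CO1 | starting material
5 | [3-(5,5-dimethyl-1,3-dioxan-2-yl)furan-2-yl]lithium | [Li]c1occc1C1OCC(C)(C)CO1 | intermediate
6 | 2-[3-(5,5-dimethyl-1,3-dioxan-2-yl)furan-2-yl]ethan-1-ol | OCCc1occc1C1OCC(C)(C)CO1 | intermediate
7 | 2-[3-(5,5-dimethyl-1,3-dioxan-2-yl)furan-2-yl]acetaldehyde | O=CCc1occc1C1OCC(C)(C)CO1 | intermediate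
8 | 2-[3-(5,5-dimethyl-1,3-dioxan-2-yl)furan-2-yl]acetic acid | OC(=O)Cc1occc1C1OCC(C)(C)CO1 | intermediate
9 | (4S)-4-benzyl-1,3-oxazolidin-2-one | O=C1N[C@@H](Cc2ccccc2)CO1 | starting material
10 | 2-[3-(5,5-dimethyl-1,3-dioxan-2-yl)furan-2-yl]acetic 2,2-dimethylpropanoic anhydride | CC(C)(C)C(=O)OC(=O)Cc1occc1C1OCC(C)(C)CO1 | intermediate
11 | (4S)-4-benzyl-3-{2-[3-(5,5-dimethyl-1,3-dioxan-2-yl)furan-2-yl]acetyl}-1,3-oxazolidin-2-one | O=C(Cc1occc1C1OCC(C)(C)CO1)N1[C@@H](Cc2ccccc2)COC1=O | intermediate
12 | 3,4-bis(benzyloxy)benzaldehyde | O=Cc1ccc(OCc2ccccc2)c(OCc2ccccc2)c1 | starting material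
13 | (4S)-4-benzyl-3-{(Z)-1-[(dibutylboranyl)oxy]-2-[3-(5,5-dimethyl-1,3-dioxan-2-yl)furan-2-yl]ethenyl}-1,3-oxazolidin-2-one | CCCCB(CCCC)O/C(=C\c1occc1C1OCC(C)(C)CO1)N1[C@@H](Cc2ccccc2)COC1=O | intermediate
14 | (4S)-4-benzyl-3-{(2R,3S)-3-[3,4-bis(benzyloxy)phenyl]-2-[3-(5,5-dimethyl-1,3-dioxan-2-yl)furan-2-yl]-3-hydroxypropanoyl}-1,3-oxazolidin-2-one | O=C([C@H]([C@H](O)c1ccc(OCc2ccccc2)c(OCc2ccccc2)c1)c1occc1C1OCC(C)(C)CO1)N1[C@@H](Cc2ccccc2)COC1=O | intermediate
15 | (1S,2R)-1-[3,4-bis(benzyloxy)phenyl]-2-[3-(5,5-dimethyl-1,3-dioxan-2-yl)furan-2-yl]propane-1,3-diol | OC[C@H]([C@H](O)c1ccc(OCc2ccccc2)c(OCc2ccccc2)c1)c1occc1C1OCC(C)(C)CO1 | intermediate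
16 | (1S,2R)-1-[3,4-bis(benzyloxy)phenyl]-3-[(tert-butyldiphenylsilyl)oxy]-2-[3-(5,5-dimethyl-1,3-dioxan-2-yl)furan-2-yl]propan-1-ol | CC(C)(C)[Si](c1ccccc1)(c1ccccc1)OC[C@H]([C@H](O)c1ccc(OCc2ccccc2)c(OCc2ccccc2)c1)c1occc1C1OCC(C)(C)CO1 | intermediate
17 | trichloroethylene | ClC=C(Cl)Cl | starting material
18 | tert-butyl{[(2R,3S)-3-[3,4-bis(benzyloxy)phenyl]-3-{[(E)-1,2-dichloroethenyl]oxy}-2-[3-(5,5-dimethyl-1,3-dioxan-2-yl)furan-2-yl]propyl]oxy}diphenylsilane | CC(C)(C)[Si](c1ccccc1)(c1ccccc1)OC[C@H]([C@H](O/C(Cl)=C\Cl)c1ccc(OCc2ccccc2)c(OCc2ccccc2)c1)c1occc1C1OCC(C)(C)CO1 | intermediate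
19 | lithium alkynyl ether: 20 with lithium in place of the acetylenic hydrogen | CC(C)(C)[Si](c1ccccc1)(c1ccccc1)OC[C@H]([C@H](OC#C[Li])c1ccc(OCc2ccccc2)c(OCc2ccccc2)c1)c1occc1C1OCC(C)(C)CO1 | intermediate
20 | tert-butyl{[(2R,3S)-3-[3,4-bis(benzyloxy)phenyl]-2-[3-(5,5-dimethyl-1,3-dioxan-2-yl)furan-2-yl]-3-(ethynyloxy)propyl]oxy}diphenylsilane | CC(C)(C)[Si](c1ccccc1)(c1ccccc1)OC[C@H]([C@H](OC#C)c1ccc(OCc2ccccc2)c(OCc2ccccc2)c1)c1occc1C1OCC(C)(C)CO1 | intermediate
21 | oxepine: the 2,3-dihydrofuran ring of 23 fused through C3a–C7a to an oxepine whose oxygen links C6 and C7 (double bonds C3a=C4, C5=C6, C7=C7a); substituents and configuration at C2 and C3 as in 23 | CC(C)(C)[Si](c1ccccc1)(c1ccccc1)OC[C@H]1C2=C(C3OCC(C)(C)CO3)C=COC=C2O[C@@H]1c1ccc(OCc2ccccc2)c(OCc2ccccc2)c1 | intermediate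
22 | arene oxide: 6,7-epoxy-6,7-dihydro form of the ring system of 23 (epoxide oxygen bridging C6 and C7, double bonds C3a=C7a and C4=C5); substituents and configuration at C2 and C3 as in 23 | CC(C)(C)[Si](c1ccccc1)(c1ccccc1)OC[C@H]1C2=C(O[C@@H]1c1ccc(OCc3ccccc3)c(OCc3ccccc3)c1)C1OC1C=C2C1OCC(C)(C)CO1 | intermediate
23 | (2S,3R)-2-[3,4-bis(benzyloxy)phenyl]-3-{[(tert-butyldiphenylsilyl)oxy]methyl}-4-(5,5-dimethyl-1,3-dioxan-2-yl)-2,3-dihydro-1-benzofuran-7-ol | CC(C)(C)[Si](c1ccccc1)(c1ccccc1)OC[C@H]1c2c(C3OCC(C)(C)CO3)ccc(O)c2O[C@@H]1c1ccc(OCc2ccccc2)c(OCc2ccccc2)c1 | intermediate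
24 | {[(2S,3R)-7-(benzyloxy)-2-[3,4-bis(benzyloxy)phenyl]-4-(5,5-dimethyl-1,3-dioxan-2-yl)-2,3-dihydro-1-benzofuran-3-yl]methoxy}(tert-butyl)diphenylsilane | CC(C)(C)[Si](c1ccccc1)(c1ccccc1)OC[C@H]1c2c(C3OCC(C)(C)CO3)ccc(OCc3ccccc3)c2O[C@@H]1c1ccc(OCc2ccccc2)c(OCc2ccccc2)c1 | intermediate
25 | [(2S,3R)-7-(benzyloxy)-2-[3,4-bis(benzyloxy)phenyl]-4-(5,5-dimethyl-1,3-dioxan-2-yl)-2,3-dihydro-1-benzofuran-3-yl]methanol | OC[C@H]1c2c(C3OCC(C)(C)CO3)ccc(OCc3ccccc3)c2O[C@@H]1c1ccc(OCc2ccccc2)c(OCc2ccccc2)c1 | intermediate
26 | (2S,3S)-7-(benzyloxy)-2-[3,4-bis(benzyloxy)phenyl]-4-(5,5-dimethyl-1,3-dioxan-2-yl)-2,3-dihydro-1-benzofuran-3-carbaldehyde | O=C[C@H]1c2c(C3OCC(C)(C)CO3)ccc(OCc3ccccc3)c2O[C@@H]1c1ccc(OCc2ccccc2)c(OCc2ccccc2)c1 | intermediate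
27 | (2S,3S)-7-(benzyloxy)-2-[3,4-bis(benzyloxy)phenyl]-4-(5,5-dimethyl-1,3-dioxan-2-yl)-2,3-dihydro-1-benzofuran-3-carboxylic acid | OC(=O)[C@H]1c2c(C3OCC(C)(C)CO3)ccc(OCc3ccccc3)c2O[C@@H]1c1ccc(OCc2ccccc2)c(OCc2ccccc2)c1 | intermediate
28 | methyl (2S,3S)-7-(benzyloxy)-2-[3,4-bis(benzyloxy)phenyl]-4-(5,5-dimethyl-1,3-dioxan-2-yl)-2,3-dihydro-1-benzofuran-3-carboxylate | COC(=O)[C@H]1c2c(C3OCC(C)(C)CO3)ccc(OCc3ccccc3)c2O[C@@H]1c1ccc(OCc2ccccc2)c(OCc2ccccc2)c1 | intermediate
29 | methyl (2S,3S)-7-(benzyloxy)-2-[3,4-bis(benzyloxy)phenyl]-4-formyl-2,3-dihydro-1-benzofuran-3-carboxylate | COC(=O)[C@H]1c2c(C=O)ccc(OCc3ccccc3)c2O[C@@H]1c1ccc(OCc2ccccc2)c(OCc2ccccc2)c1 | intermediate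
30 | sodium (2R)-3-(3,4-dihydroxyphenyl)-2-hydroxypropanoate (sodium salt of (R)-danshensu) | [Na+].[O-]C(=O)[C@H](O)Cc1ccc(O)c(O)c1 | starting material
31 | benzyl (2R)-3-[3,4-bis(benzyloxy)phenyl]-2-hydroxypropanoate | O=C(OCc1ccccc1)[C@H](O)Cc1ccc(OCc2ccccc2)c(OCc2ccccc2)c1 | intermediate
32 | 2-(diethoxyphosphoryl)acetic acid | CCOP(=O)(CC(=O)O)OCC | starting material
33 | benzyl (2R)-3-[3,4-bis(benzyloxy)phenyl]-2-{[2-(diethoxyphosphoryl)acetyl]oxy}propanoate | CCOP(=O)(CC(=O)O[C@H](Cc1ccc(OCc2ccccc2)c(OCc2ccccc2)c1)C(=O)OCc1ccccc1)OCC | intermediate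
34 | methyl (2S,3S)-7-(benzyloxy)-4-[(E)-3-{[(2R)-1-(benzyloxy)-3-[3,4-bis(benzyloxy)phenyl]-1-oxopropan-2-yl]oxy}-3-oxoprop-1-en-1-yl]-2-[3,4-bis(benzyloxy)phenyl]-2,3-dihydro-1-benzofuran-3-carboxylate | COC(=O)[C@H]1c2c(/C=C/C(=O)O[C@H](Cc3ccc(OCc4ccccc4)c(OCc4ccccc4)c3)C(=O)OCc3ccccc3)ccc(OCc3ccccc3)c2O[C@@H]1c1ccc(OCc2ccccc2)c(OCc2ccccc2)c1 | intermediate
35 | monomethyl lithospermate: (2R)-3-(3,4-dihydroxyphenyl)-2-{[(2E)-3-[(2S,3S)-2-(3,4-dihydroxyphenyl)-7-hydroxy-3-(methoxycarbonyl)-2,3-dihydro-1-benzofuran-4-yl]prop-2-enoyl]oxy}propanoic acid | COC(=O)[C@H]1c2c(/C=C/C(=O)O[C@H](Cc3ccc(O)c(O)c3)C(=O)O)ccc(O)c2O[C@@H]1c1ccc(O)c(O)c1 | target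

## Step count and least certain steps

Total step count: 18. Longest linear sequence: 16 (steps 1–14, 17 and 18); steps 15 and 16 form the side-chain branch.

**Step 9 (key step).** The most likely failure is loss of the ynol ether before furan C2 can attack. The gold-activated ether resembles a ketene oxonium ion, and the benzylic C–O bond, para to a benzyloxy group, can ionise or rearrange sigmatropically. Addition of the product phenol to unreacted ynol ether and hydrolysis by traces of acid are further drains.

The fallback gives up the de novo construction of ring A and rearranges a preformed arene; it sets out from 12 (and 31) and comes back at 34. Benzylation of purchased 1-(2,3-dihydroxyphenyl)ethanone at the non-chelated hydroxyl (BnBr, K2CO3) should give the acetophenone F1. Claisen–Schmidt condensation of F1 with 12 should give the chalcone F2, and asymmetric intramolecular oxa-Michael addition with a bifunctional cinchona-alkaloid thiourea should close the (2S)-flavanone F3. Oxidative ring contraction (PhI(OAc)2, H2SO4, HC(OMe)3) should give the trans methyl ester F4, and careful saponification (LiOH, THF/H2O, 0 °C) the acid F5. A carboxylate-directed C–H olefination at C4 (Pd(OAc)2, N-acetyl amino acid ligand, KHCO3, O2) with the acrylate F6, made from 31 and acryloyl chloride, should give the olefinated acid F7. Methylation (MeI, KHCO3) returns to 34.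

**Step 8.** The most likely failures are silyl migration from the primary to the secondary oxygen in the potassium alkoxide (which would put the ynol ether on the wrong oxygen), sluggish addition of the hindered alkoxide to dichloroacetylene, metalation of benzyl ethers or the furan by n-BuLi, and thermal rearrangement of the product during isolation.

The fallback avoids any alkoxide; it sets out from 16 and comes back at 20. Formylation (acetic formic anhydride, pyridine) should give the formate F8. Ramirez-type dibromo-olefination of the formate carbonyl (CBr4, PPh3, Et3N, CH2Cl2) should give the 2,2-dibromovinyl ether F9. n-BuLi (2.2 equiv, THF, −78 °C) followed by methanol should convert F9 into 20.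

**Step 18.** The most likely failures are ionisation of the para-oxygenated benzylic C2–O1 bond by the Lewis acid (ring opening or epimerisation at C2), incomplete cleavage of the benzyl ester or partial cleavage of the methyl ester, and oxidation of the liberated catechols on work-up.

The fallback removes the benzyl groups by hydrogenolysis before the alkene exists and then joins unprotected partners; it sets out from 28 and 31 and comes back at 35. Hydrogenolysis of 28 (H2, Pd/C, EtOAc) should give the triphenol acetal F10, and aqueous acid the triphenol aldehyde F11. Heating 31 with Meldrum's acid (toluene, 90 °C) should give the malonate half-ester F12, and hydrogenolysis (H2, Pd/C) the free half-ester F13. Knoevenagel–Doebner condensation of F11 with F13 (pyridine, piperidine cat., 45 °C), which tolerates free phenols and decarboxylates in situ, should give 35; the base sensitivity of C3 is the price of this path.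

**Step 3.** The most likely failures are oxidative degradation of the electron-rich furan, self-condensation of the intermediate furylacetaldehyde 7, and partial acetal hydrolysis.

The fallback installs the acetic acid unit at the acid oxidation level by cross-coupling; it sets out from 3 and comes back at 8. Lithiation of 3 as in step 2 and quenching with BrCl2CCCl2Br should give the 2-bromofuran F14. Coupling with the Reformatsky reagent BrZnCH2CO2Et (Pd2(dba)3, XPhos, THF, rt → 60 °C) should give the ethyl ester F15, and LiOH in THF/H2O the acid 8.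

## Further compounds

F1 | step 9 | 1-[3-(benzyloxy)-2-hydroxyphenyl]ethan-1-one | CC(=O)c1cccc(OCc2ccccc2)c1O
F2 | step 9 | (E)-1-[3-(benzyloxy)-2-hydroxyphenyl]-3-[3,4-bis(benzyloxy)phenyl]prop-2-en-1-one | O=C(/C=C/c1ccc(OCc2ccccc2)c(OCc2ccccc2)c1)c1cccc(OCc2ccccc2)c1O
F3 | step 9 | (2S)-8-(benzyloxy)-2-[3,4-bis(benzyloxy)phenyl]-2,3-dihydro-4H-chromen-4-one | O=C1C[C@@H](c2ccc(OCc3ccccc3)c(OCc3ccccc3)c2)Oc2c(OCc3ccccc3)cccc21
F4 | step 9 | methyl (2S,3S)-7-(benzyloxy)-2-[3,4-bis(benzyloxy)phenyl]-2,3-dihydro-1-benzofuran-3-carboxylate | COC(=O)[C@H]1c2cccc(OCc3ccccc3)c2O[C@@H]1c1ccc(OCc2ccccc2)c(OCc2ccccc2)c1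
F5 | step 9 | (2S,3S)-7-(benzyloxy)-2-[3,4-bis(benzyloxy)phenyl]-2,3-dihydro-1-benzofuran-3-carboxylic acid | OC(=O)[C@H]1c2cccc(OCc3ccccc3)c2O[C@@H]1c1ccc(OCc2ccccc2)c(OCc2ccccc2)c1
F6 | step 9 | benzyl (2R)-3-[3,4-bis(benzyloxy)phenyl]-2-(prop-2-enoyloxy)propanoate | C=CC(=O)O[C@H](Cc1ccc(OCc2ccccc2)c(OCc2ccccc2)c1)C(=O)OCc1ccccc1
F7 | step 9 | (2S,3S)-7-(benzyloxy)-4-[(E)-3-{[(2R)-1-(benzyloxy)-3-[3,4-bis(benzyloxy)phenyl]-1-oxopropan-2-yl]oxy}-3-oxoprop-1-en-1-yl]-2-[3,4-bis(benzyloxy)phenyl]-2,3-dihydro-1-benzofuran-3-carboxylic acid | OC(=O)[C@H]1c2c(/C=C/C(=O)O[C@H](Cc3ccc(OCc4ccccc4)c(OCc4ccccc4)c3)C(=O)OCc3ccccc3)ccc(OCc3ccccc3)c2O[C@@H]1c1ccc(OCc2ccccc2)c(OCc2ccccc2)c1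
F8 | step 8 | (1S,2R)-1-[3,4-bis(benzyloxy)phenyl]-3-[(tert-butyldiphenylsilyl)oxy]-2-[3-(5,5-dimethyl-1,3-dioxan-2-yl)furan-2-yl]propyl formate | CC(C)(C)[Si](c1ccccc1)(c1ccccc1)OC[C@H]([C@H](OC=O)c1ccc(OCc2ccccc2)c(OCc2ccccc2)c1)c1occc1C1OCC(C)(C)CO1
F9 | step 8 | tert-butyl{[(2R,3S)-3-[3,4-bis(benzyloxy)phenyl]-3-[(2,2-dibromoethenyl)oxy]-2-[3-(5,5-dimethyl-1,3-dioxan-2-yl)furan-2-yl]propyl]oxy}diphenylsilane | CC(C)(C)[Si](c1ccccc1)(c1ccccc1)OC[C@H]([C@H](OC=C(Br)Br)c1ccc(OCc2ccccc2)c(OCc2ccccc2)c1)c1occc1C1OCC(C)(C)CO1
F10 | step 18 | methyl (2S,3S)-2-(3,4-dihydroxyphenyl)-4-(5,5-dimethyl-1,3-dioxan-2-yl)-7-hydroxy-2,3-dihydro-1-benzofuran-3-carboxylate | COC(=O)[C@H]1c2c(C3OCC(C)(C)CO3)ccc(O)c2O[C@@H]1c1ccc(O)c(O)c1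
F11 | step 18 | methyl (2S,3S)-2-(3,4-dihydroxyphenyl)-4-formyl-7-hydroxy-2,3-dihydro-1-benzofuran-3-carboxylate | COC(=O)[C@H]1c2c(C=O)ccc(O)c2O[C@@H]1c1ccc(O)c(O)c1
F12 | step 18 | 3-{[(2R)-1-(benzyloxy)-3-[3,4-bis(benzyloxy)phenyl]-1-oxopropan-2-yl]oxy}-3-oxopropanoic acid | OC(=O)CC(=O)O[C@H](Cc1ccc(OCc2ccccc2)c(OCc2ccccc2)c1)C(=O)OCc1ccccc1
F13 | step 18 | (2R)-2-[(carboxyacetyl)oxy]-3-(3,4-dihydroxyphenyl)propanoic acid | OC(=O)CC(=O)O[C@H](Cc1ccc(O)c(O)c1)C(=O)O
F14 | step 3 | 2-(2-bromofuran-3-yl)-5,5-dimethyl-1,3-dioxane | CC1(C)COC(c2ccoc2Br)OC1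
F15 | step 3 | ethyl 2-[3-(5,5-dimethyl-1,3-dioxan-2-yl)furan-2-yl]acetate | CCOC(=O)Cc1occc1C1OCC(C)(C)CO1
A1 | alternative 1 | methyl (2E)-3-[3-(benzyloxy)-4-hydroxyphenyl]prop-2-enoate | COC(=O)/C=C/c1ccc(O)c(OCc2ccccc2)c1
A2 | alternative 1 | tert-butyl (2R)-3-[3,4-bis(benzyloxy)phenyl]-2-{[(2E)-3-[4-(benzyloxy)-3-hydroxyphenyl]prop-2-enoyl]oxy}propanoate | O=C(/C=C/c1ccc(OCc2ccccc2)c(O)c1)O[C@H](Cc1ccc(OCc2ccccc2)c(OCc2ccccc2)c1)C(=O)OC(C)(C)C
A3 | alternative 1 | methyl (2S,3S)-7-(benzyloxy)-2-[3-(benzyloxy)-4-hydroxyphenyl]-4-[(E)-3-{[(2R)-3-[3,4-bis(benzyloxy)phenyl]-1-(tert-butoxy)-1-oxopropan-2-yl]oxy}-3-oxoprop-1-en-1-yl]-2,3-dihydro-1-benzofuran-3-carboxylate | COC(=O)[C@H]1c2c(/C=C/C(=O)O[C@H](Cc3ccc(OCc4ccccc4)c(OCc4ccccc4)c3)C(=O)OC(C)(C)C)ccc(OCc3ccccc3)c2O[C@@H]1c1ccc(O)c(OCc2ccccc2)c1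
A4 | alternative 2 | (2S)-8-(benzyloxy)-2-[3,4-bis(benzyloxy)phenyl]-5-bromo-2,3-dihydro-4H-chromen-4-one | O=C1C[C@@H](c2ccc(OCc3ccccc3)c(OCc3ccccc3)c2)Oc2c(OCc3ccccc3)ccc(Br)c21
A5 | alternative 2 | methyl (2S,3S)-7-(benzyloxy)-2-[3,4-bis(benzyloxy)phenyl]-4-bromo-2,3-dihydro-1-benzofuran-3-carboxylate | COC(=O)[C@H]1c2c(Br)ccc(OCc3ccccc3)c2O[C@@H]1c1ccc(OCc2ccccc2)c(OCc2ccccc2)c1
A6 | alternative 3 | methyl (2S,3S)-2-[3,4-bis(benzyloxy)phenyl]-5-[(tert-butyldimethylsilyl)oxy]-4-(3,3-dimethoxyprop-1-en-2-yl)-2,3-dihydrofuran-3-carboxylate | COC(=O)[C@H]1C(C(=C)C(OC)OC)=C(O[Si](C)(C)C(C)(C)C)O[C@@H]1c1ccc(OCc2ccccc2)c(OCc2ccccc2)c1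
A7 | alternative 3 | but-3-yn-2-one | CC(=O)C#C
A8 | alternative 3 | methyl (2S,3S)-7-acetyl-2-[3,4-bis(benzyloxy)phenyl]-4-(dimethoxymethyl)-2,3-dihydro-1-benzofuran-3-carboxylate | COC(=O)[C@H]1c2c(C(OC)OC)ccc(C(C)=O)c2O[C@@H]1c1ccc(OCc2ccccc2)c(OCc2ccccc2)c1
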